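Each catalyst must go round the cycle 50.0 times, on average, to turn the charge of starting material into product, so we ask how long one round takes.

| flask | starting material | coupling partner | free catalyst | time | remark |
|---|---|---|---|---|---|
| north | 0.0020 M (fed, over 24.0 s) | 5.00 mM | 40 µM | 30 s | all but starting material at the start; starting material goes in evenly over 24.0 s, the run ends at 30 s |
| north-west | 0.0020 M | 5.00 mM | 40 µM | 30 s | everything together in a closed stirred flask, run for 30 s |
| north-east | 0.0020 M | 5.00 mM | 40 µM |  | one stirred flow tank at steady state, fed with the mixture as stated, mean residence time 30 s |
| south-west | 0.0020 M | 5.00 mM | 40 µM |  | one stirred flow tank at steady state, fed with the mixture as stated, mean residence time 300 s |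

    catalyst intermediate C → free catalyst + product (k1 = 2.4 s⁻¹)
    coupling partner + catalyst intermediate B → catalyst intermediate C (k2 = 2600 M⁻¹ s⁻¹)
    2 free catalyst ⇌ resting dimer, settled at all times (K3 = 9600 M⁻¹)
    starting material + free catalyst → catalyst intermediate A (k4 = 98000 M⁻¹ s⁻¹)
    coupling partner ⇌ dormant form (K5 = 1.6, k5 = 0.022 s⁻¹)
    catalyst intermediate A ⇌ catalyst intermediate B (K6 = 1.7, k6 = 200 s⁻¹)
    2 catalyst intermediate B → spent catalyst (k7 = 16000 M⁻¹ s⁻¹)

* the set-up with the highest amount of product at the outlet or at the end, in percent of the starting material put in ("none" if the first two lie within 2 percentage points) (north / north-west / north-east / south-west / none)
* amount of product at the outlet or at the end, in percent of the starting material put in, north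
* amount of product at the outlet or at the end, in percent of the starting material put in, north-west
* amount of product at the outlet or at the end, in percent of the starting material put in, north-east
* amount of product at the outlet or at the end, in percent of the starting material put in, south-west

- in percentages every species weighs as the starting material in it: one spent catalyst counts as two
- a doubled species enters its step squared and goes two at a time
- the stated concentrations are those of everything mixed, before any reaction; amounts are the same in each set-up
- the feed brings no volume worth counting
- run time (north): 30 s

We follow one catalyst round the cycle and add up its waits. Catalyst intermediate C leaves at 2.4 s⁻¹, so it waits the reciprocal of that. Catalyst intermediates A and B interconvert far faster than B leaves, so they stand at balance. The pair then drains through B, whose share of the pair is 1.7 parts in one part more. Free catalyst waits for starting material.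

wait at C = 0.417 s
wait at A and B, coupling partner as charged = 0.122 s
wait at free catalyst, starting material as charged = 0.00510 s

Their sum, 0.544 s, is the turn time: the mean time for one round. At these concentrations C holds the catalyst longest, so it is the resting state.

Multiplying by the rounds needed gives a charge time of 27.2 s. That lies under the 30 s of north and north-west, but it holds coupling partner and catalyst at their charge, and in those two flasks both run down, so it gives no number for either. We commit to no figure for those two flasks.

A tank can be reckoned further, since at steady state its concentrations do not change with time. Coupling partner shares itself with the dormant form, and the turn time is taken at what remains, leaving out the wait at free catalyst. The fraction of running catalyst present as B is its own wait, the reciprocal of k[coupling partner], over the turn time. With x the catalyst not spent, and a the factor of loss to spent catalyst, the balance is: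

40 µM − x = a · x · x, with a = 2 · 16000 M⁻¹ s⁻¹ · fraction · fraction · residence time

In north-east we take product at half the charge:

dormant form per coupling partner = 0.467
[coupling partner] = 2.73 mM
turn time = 0.641 s
fraction as B = 0.220
a = 46500 M⁻¹
x = 20.5 µM
product = x · residence time / turn time = 47.9%

In south-west, with its 300 s, we take product at the whole charge:

dormant form per coupling partner = 1.29
[coupling partner] = 1.31 mM
turn time = 0.883 s
fraction as B = 0.332
a = 1.06 × 10⁶ M⁻¹
x = 5.69 µM
product = 96.7%

The forecast gave north 60%, north-west 61%, north-east 48% and south-west 96%, named south-west best, and held that “slow feeding barely helps because the starting material still builds up”.

The simulation gives north 61.3%, north-west 63.1%, north-east 47.4% and south-west 96.2%, with south-west best.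

In north-west the half-life of catalyst intermediate C by its own step alone, 0.29 s, is longer than the 0.053 s of catalyst intermediate B at the charged coupling partner, and the wait at C is 76.7% of the turn time of 0.544 s. The charge time built on that turn time is 27.2 s, under the 30 s of the run, yet north-west ends with 35.0% of the starting material still standing, and left until 300 s it reaches 98.1% product.

The constants were chosen freely; the run is a simulation.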